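**Retrosynthetic overview**

1. Target 21 ⇐ ester cleavage and radical denitration ⇐ nitro bicycle 19 ⇐ open-chain nitro alcohol 18; one oxidative step makes the C6–C7 bond of the cyclohexane (ring B) and the O–C8 bond of the oxane.
2. Enabling feature: the isopropenyl group on C9 (C7=C8, methyl on C8) lies 6-endo to the nitronate carbon C6; the tertiary C13–OH, three carbons beyond C9, captures the C8 cation; the CMe2CO2R arm on C5 locks the chair so that oxygen arrives cis to C11.
3. 18 ⇐ nitroalkene 14 + 2-methylpropanal (enamine Michael addition sets C5 and brings C3/C4) ⇐ aldehyde 11 + nitromethane (C6).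
4. 11 ⇐ temporary iodo-γ-lactone 8 (C10 set by enolate methylation, opened by zinc fragmentation) ⇐ acid 6 ⇐ enantioselective Ireland–Claisen rearrangement of succinate 5 (sets C9, creates the isopropenyl group) ⇐ (R)-linalool (C13) + mono-tert-butyl succinate.
5. Ring order: temporary γ-lactone (step 5, opened in step 8), then ring B and the oxane together (step 12).

Key step: step 12

Remark on numbering: labdane-type positions are used in the text. Ring B is C5–C10 (C5 carries the CMe2CO2H arm C4/C3; C10 carries CH3 and the CH2CO2H arm C1/C2). The oxane is O, C8, C9, C11, C12, C13. C14=C15 is the vinyl group.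

Assumption: in the two reagent-controlled steps (4 and 10) the enantiomer of the chiral controller named is taken to be the one that delivers the configuration drawn; both antipodes of each controller are accessible.

Remark on mixtures: compounds 6, 7, 9, 13 and 19 are mixtures at centres that are destroyed later; those centres are left unspecified in the SMILES.

**Step 1**
Reactants: 1 (R)-linalool
Product: 2 (3R)-3,7-dimethyl-3-(triethylsilyloxy)octa-1,6-diene
Conditions: Et3SiOTf, 2,6-lutidine, CH2Cl2, −78 to 0 °C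
Reagents that add atoms: triethylsilyl trifluoromethanesulfonate, CC[Si](CC)(CC)OS(=O)(=O)C(F)(F)F
Why: Silylation of the tertiary allylic alcohol with the silyl triflate is routine and masks the C13 hydroxyl against the iodine and boron electrophiles used later, the C13 stereocenter being carried unchanged from the chiral pool.

**Step 2**
Reactants: 2 (3R)-3,7-dimethyl-3-(triethylsilyloxy)octa-1,6-diene
Product: 3 (2E,6R)-2,6-dimethyl-6-(triethylsilyloxy)octa-2,7-dien-1-ol
Conditions: SeO2 (cat.), t-BuOOH, CH2Cl2, rt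
Reagents that add atoms: tert-butyl hydroperoxide, CC(C)(C)OO
Why: SeO2-catalysed allylic oxidation (ene reaction then [2,3]-shift) should hydroxylate the E-methyl group of the trisubstituted alkene selectively and give the E-allylic alcohol needed for the sigmatropic step.

**Step 3**
Reactants: 3 (2E,6R)-2,6-dimethyl-6-(triethylsilyloxy)octa-2,7-dien-1-ol; 4 4-tert-butoxy-4-oxobutanoic acid
Product: 5 1-tert-butyl 4-[(2E,6R)-2,6-dimethyl-6-(triethylsilyloxy)octa-2,7-dien-1-yl] butanedioate
Conditions: DCC, DMAP (cat.), CH2Cl2, 0 °C to rt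
Reagents that add atoms: none
Why: Steglich esterification of the primary allylic alcohol with the succinic half-ester is reliable and installs the C5/C10/C1/C2 unit as the enolisable partner.

**Step 4**
Reactants: 5 1-tert-butyl 4-[(2E,6R)-2,6-dimethyl-6-(triethylsilyloxy)octa-2,7-dien-1-yl] butanedioate
Product: 6 (3S,6R)-2-(2-tert-butoxy-2-oxoethyl)-6-methyl-3-(prop-1-en-2-yl)-6-(triethylsilyloxy)oct-7-enoic acid
Conditions: (S,S)-2-bromo-4,5-diphenyl-1,3-bis[3,5-bis(trifluoromethyl)phenylsulfonyl]-1,3,2-diazaborolidine, Et3N, toluene–hexane, −78 °C then 4 °C; aqueous work-up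
Reagents that add atoms: none
Why: Enantioselective Ireland–Claisen rearrangement of the boron enolate formed at the allyl ester (the tert-butyl ester being too hindered to bind boron) through a chair transition state should form the C9–C10 bond and the isopropenyl group, the chiral sulfonamide ligands on boron deciding which face of the E-alkene is attacked and thereby the C9 configuration, while the C10 centre made at the same time is re-enolised in step 6.

**Step 5**
Reactants: 6 (3S,6R)-2-(2-tert-butoxy-2-oxoethyl)-6-methyl-3-(prop-1-en-2-yl)-6-(triethylsilyloxy)oct-7-enoic acid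
Product: 7 tert-butyl 2-{(4S)-5-(iodomethyl)-5-methyl-4-[(3R)-3-methyl-3-(triethylsilyloxy)pent-4-en-1-yl]-2-oxooxolan-3-yl}acetate
Conditions: I2, NaHCO3, MeCN–H2O, 0 °C
Reagents that add atoms: iodine, II
Why: 5-exo iodolactonisation of the γ,δ-unsaturated acid onto the 1,1-disubstituted alkene should place C10 in a γ-lactone next to the C9 stereocenter and mask the isopropenyl group, the new carbinol centre at C8 being inconsequential.

**Step 6**
Reactants: 7 tert-butyl 2-{(4S)-5-(iodomethyl)-5-methyl-4-[(3R)-3-methyl-3-(triethylsilyloxy)pent-4-en-1-yl]-2-oxooxolan-3-yl}acetate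
Product: 8 tert-butyl 2-{(3R,4S)-5-(iodomethyl)-3,5-dimethyl-4-[(3R)-3-methyl-3-(triethylsilyloxy)pent-4-en-1-yl]-2-oxooxolan-3-yl}acetate
Conditions: LiN(i-Pr)2, THF, −78 °C; MeI, −78 to −20 °C
Reagents that add atoms: iodomethane, CI
Why: Alkylation of the γ-lactone enolate (more acidic than the tert-butyl ester) should occur anti to the adjacent C9 side chain, so that methyl enters trans to C11 and the quaternary C10 centre is set under cyclic control whichever C10 epimer of 7 is used.

**Step 7**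
Reactants: 8 tert-butyl 2-{(3R,4S)-5-(iodomethyl)-3,5-dimethyl-4-[(3R)-3-methyl-3-(triethylsilyloxy)pent-4-en-1-yl]-2-oxooxolan-3-yl}acetate
Product: 9 tert-butyl 2-{(3R,4S)-2-hydroxy-5-(iodomethyl)-3,5-dimethyl-4-[(3R)-3-methyl-3-(triethylsilyloxy)pent-4-en-1-yl]oxolan-3-yl}acetate
Conditions: i-Bu2AlH (1.1 equiv), CH2Cl2, −78 °C
Reagents that add atoms: none
Why: Partial reduction of a lactone to the lactol with one equivalent of i-Bu2AlH at low temperature should be selective over the hindered tert-butyl ester.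

**Step 8**
Reactants: 9 tert-butyl 2-{(3R,4S)-2-hydroxy-5-(iodomethyl)-3,5-dimethyl-4-[(3R)-3-methyl-3-(triethylsilyloxy)pent-4-en-1-yl]oxolan-3-yl}acetate
Product: 11 tert-butyl (3R,4R,7R)-3-formyl-7-hydroxy-3,7-dimethyl-4-(prop-1-en-2-yl)non-8-enoate, via silyl ether aldehyde 10 (not isolated)
Conditions: Zn, AcOH, THF, rt; then Bu4NF, THF, 0 °C
Reagents that add atoms: none
Why: Zinc-mediated reductive fragmentation of the β-iodo lactol (Bernet–Vasella type) should regenerate the isopropenyl group and release C5 as the non-enolisable aldehyde, after which fluoride removes the silyl group without touching a stereocenter.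

**Step 9**
Reactants: 11 tert-butyl (3R,4R,7R)-3-formyl-7-hydroxy-3,7-dimethyl-4-(prop-1-en-2-yl)non-8-enoate; 12 nitromethane
Product: 14 tert-butyl (3R,4R,7R)-7-hydroxy-3,7-dimethyl-3-[(E)-2-nitroethenyl]-4-(prop-1-en-2-yl)non-8-enoate, via nitro alcohol 13 (not isolated)
Conditions: MeNO2, tetramethylguanidine (cat.), THF, 0 °C; then DCC, CuCl (cat.), Et2O, rt
Reagents that add atoms: none
Why: Henry reaction of the aldehyde followed by carbodiimide dehydration of the β-nitro alcohol (which leaves the tertiary alcohol alone) should give the E-nitroalkene and introduce C6 as a latent carbanion and radical site.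

**Step 10**
Reactants: 14 tert-butyl (3R,4R,7R)-7-hydroxy-3,7-dimethyl-3-[(E)-2-nitroethenyl]-4-(prop-1-en-2-yl)non-8-enoate; 15 2-methylpropanal
Product: 16 tert-butyl (3R,4R,7R)-3-[(2R)-3,3-dimethyl-1-nitro-4-oxobutan-2-yl]-7-hydroxy-3,7-dimethyl-4-(prop-1-en-2-yl)non-8-enoate
Conditions: 2-methylpropanal (excess), primary amine–thiourea catalyst from (1R,2R)-cyclohexane-1,2-diamine (20 mol %), H2O (5 equiv), CH2Cl2, rt
Reagents that add atoms: none
Why: Enamine-catalysed Michael addition of an α,α-disubstituted aldehyde to a nitroalkene should form the C4–C5 bond, the C5 configuration being set by the catalyst, which holds the nitro group on its thiourea and delivers the enamine to one face of the alkene.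

**Step 11**
Reactants: 16 tert-butyl (3R,4R,7R)-3-[(2R)-3,3-dimethyl-1-nitro-4-oxobutan-2-yl]-7-hydroxy-3,7-dimethyl-4-(prop-1-en-2-yl)non-8-enoate
Product: 18 tert-butyl (3R,4R,7R)-3-[(2R)-4-tert-butoxy-3,3-dimethyl-1-nitro-4-oxobutan-2-yl]-7-hydroxy-3,7-dimethyl-4-(prop-1-en-2-yl)non-8-enoate, via carboxylic acid 17 (not isolated)
Conditions: NaClO2, NaH2PO4, 2-methyl-2-butene, t-BuOH–H2O, rt; then tert-butyl 2,2,2-trichloroacetimidate, CH2Cl2–cyclohexane, rt
Reagents that add atoms: sodium chlorite, [Na+].[O-]Cl=O; tert-butyl 2,2,2-trichloroacetimidate, CC(C)(C)OC(=N)C(Cl)(Cl)Cl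
Why: Pinnick oxidation should convert the aldehyde to the acid without touching the alkenes or the nitro group, and the imidate then esterifies the hindered acid by O-alkylation under self-catalysis so that no free carboxylate is exposed to the oxidant of step 12.

**Step 12**
Reactants: 18 tert-butyl (3R,4R,7R)-3-[(2R)-4-tert-butoxy-3,3-dimethyl-1-nitro-4-oxobutan-2-yl]-7-hydroxy-3,7-dimethyl-4-(prop-1-en-2-yl)non-8-enoate
Product: 19 tert-butyl 2-[(2R,4aS,5S,6R,8aR)-5-(2-tert-butoxy-2-oxoethyl)-2-ethenyl-2,5,8a-trimethyl-7-nitro-octahydro-2H-chromen-6-yl]-2-methylpropanoate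
Conditions: KOt-Bu (1.05 equiv), THF, −40 °C; then (NH4)2Ce(NO3)6 (2.2 equiv), NaHCO3, MeCN, −40 to 0 °C
Reagents that add atoms: none
Why: Proposed new method: the potassium nitronate of 18 is oxidised by single-electron transfer to tetravalent cerium to the electrophilic α-nitroalkyl radical at C6, which adds to the terminal carbon C7 of the isopropenyl group; the tertiary C8 radical is oxidised by a second equivalent to the cation, which the C13 hydroxyl captures. The closest known reaction types are the (NH4)2Ce(NO3)6-mediated additions of nitronate-derived radicals to electron-rich alkenes and the Mn(OAc)3/Cu(OAc)2 oxidative cyclisations of 1,3-dicarbonyl compounds that end by cation capture; what is new is the intramolecular use of a simple nitronate with an alcohol as terminator, two nucleophilic carbons (C6 and C7) being joined by oxidation. Ring B closes in the 6-endo-trig mode (C6–C7) and the oxane closes by capture of the C8 cation through a six-membered transition state (O–C8). The only lasting new stereocenter, C8, is controlled by the chair transition state in which the bulky CMe2CO2t-Bu group on C5 is equatorial, which makes the C10 methyl and the C9–C11 bond axial, so that oxygen can reach C8 only on the face of C11 (cis-fused oxane, C8 methyl axial); the nitro-bearing C6 centre is erased in step 13. The step needs 6-endo over 5-exo closure, which the 1,1-disubstituted alkene secures because attack of the electrophilic radical at the unsubstituted terminus gives the tertiary radical, and it needs capture by the internal hydroxyl rather than by nitrate or solvent, which the six-membered proximity secures.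

**Step 13**
Reactants: 19 tert-butyl 2-[(2R,4aS,5S,6R,8aR)-5-(2-tert-butoxy-2-oxoethyl)-2-ethenyl-2,5,8a-trimethyl-7-nitro-octahydro-2H-chromen-6-yl]-2-methylpropanoate
Product: 20 tert-butyl 2-[(2R,4aS,5S,6R,8aR)-5-(2-tert-butoxy-2-oxoethyl)-2-ethenyl-2,5,8a-trimethyl-octahydro-2H-chromen-6-yl]-2-methylpropanoate
Conditions: Bu3SnH, AIBN, toluene, 110 °C
Reagents that add atoms: none
Why: Radical denitration of the secondary nitro group in a stannyl radical chain should replace NO2 by H and erase the C6 centre without affecting the other stereocenters or the remote vinyl group.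

**Step 14**
Reactants: 20 tert-butyl 2-[(2R,4aS,5S,6R,8aR)-5-(2-tert-butoxy-2-oxoethyl)-2-ethenyl-2,5,8a-trimethyl-octahydro-2H-chromen-6-yl]-2-methylpropanoate
Product: 21 2-[(2R,4aS,5S,6R,8aR)-5-(carboxymethyl)-2-ethenyl-2,5,8a-trimethyl-octahydro-2H-chromen-6-yl]-2-methylpropanoic acid
Conditions: 85% aq. H3PO4, toluene, rt to 40 °C
Reagents that add atoms: none
Why: Acidolysis of both tert-butyl esters by loss of 2-methylpropene should proceed under conditions mild enough to leave the tertiary allylic ether and the vinyl group intact.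

**Compound list**

1 | (R)-linalool, (3R)-3,7-dimethylocta-1,6-dien-3-ol | C=C[C@@](O)(C)CCC=C(C)C | starting material
2 | (3R)-3,7-dimethyl-3-(triethylsilyloxy)octa-1,6-diene | C=C[C@@](O[Si](CC)(CC)CC)(C)CCC=C(C)C | intermediate
3 | (2E,6R)-2,6-dimethyl-6-(triethylsilyloxy)octa-2,7-dien-1-ol | C=C[C@@](O[Si](CC)(CC)CC)(C)CC/C=C(\C)CO | intermediate
4 | 4-tert-butoxy-4-oxobutanoic acid (mono-tert-butyl succinate) | OC(=O)CCC(=O)OC(C)(C)C | starting material
5 | 1-tert-butyl 4-[(2E,6R)-2,6-dimethyl-6-(triethylsilyloxy)octa-2,7-dien-1-yl] butanedioate | C=C[C@@](O[Si](CC)(CC)CC)(C)CC/C=C(\C)COC(=O)CCC(=O)OC(C)(C)C | intermediate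
6 | (3S,6R)-2-(2-tert-butoxy-2-oxoethyl)-6-methyl-3-(prop-1-en-2-yl)-6-(triethylsilyloxy)oct-7-enoic acid (C2 of the acid, i.e. C10, unspecified; erased in step 6) | C=C[C@@](O[Si](CC)(CC)CC)(C)CC[C@H](C(C)=C)C(CC(=O)OC(C)(C)C)C(=O)O | intermediate
7 | tert-butyl 2-{(4S)-5-(iodomethyl)-5-methyl-4-[(3R)-3-methyl-3-(triethylsilyloxy)pent-4-en-1-yl]-2-oxooxolan-3-yl}acetate (epimers at lactone C3 and C5) | C=C[C@@](O[Si](CC)(CC)CC)(C)CC[C@H]1C(CC(=O)OC(C)(C)C)C(=O)OC1(C)CI | intermediate
8 | tert-butyl 2-{(3R,4S)-5-(iodomethyl)-3,5-dimethyl-4-[(3R)-3-methyl-3-(triethylsilyloxy)pent-4-en-1-yl]-2-oxooxolan-3-yl}acetate (epimers at lactone C5) | C=C[C@@](O[Si](CC)(CC)CC)(C)CC[C@H]1[C@@](C)(CC(=O)OC(C)(C)C)C(=O)OC1(C)CI | intermediate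
9 | tert-butyl 2-{(3R,4S)-2-hydroxy-5-(iodomethyl)-3,5-dimethyl-4-[(3R)-3-methyl-3-(triethylsilyloxy)pent-4-en-1-yl]oxolan-3-yl}acetate (lactol; anomers and C5 epimers) | C=C[C@@](O[Si](CC)(CC)CC)(C)CC[C@H]1[C@@](C)(CC(=O)OC(C)(C)C)C(O)OC1(C)CI | intermediate
10 | tert-butyl (3R,4R,7R)-3-formyl-3,7-dimethyl-4-(prop-1-en-2-yl)-7-(triethylsilyloxy)non-8-enoate | C=C[C@@](O[Si](CC)(CC)CC)(C)CC[C@H](C(C)=C)[C@@](C)(CC(=O)OC(C)(C)C)C=O | intermediate (not isolated)
11 | tert-butyl (3R,4R,7R)-3-formyl-7-hydroxy-3,7-dimethyl-4-(prop-1-en-2-yl)non-8-enoate | C=C[C@@](O)(C)CC[C@H](C(C)=C)[C@@](C)(CC(=O)OC(C)(C)C)C=O | intermediate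
12 | nitromethane | C[N+](=O)[O-] | starting material
13 | tert-butyl (3R,4R,7R)-7-hydroxy-3-(1-hydroxy-2-nitroethyl)-3,7-dimethyl-4-(prop-1-en-2-yl)non-8-enoate (carbinol epimers) | C=C[C@@](O)(C)CC[C@H](C(C)=C)[C@@](C)(CC(=O)OC(C)(C)C)C(O)C[N+](=O)[O-] | intermediate (not isolated)
14 | tert-butyl (3R,4R,7R)-7-hydroxy-3,7-dimethyl-3-[(E)-2-nitroethenyl]-4-(prop-1-en-2-yl)non-8-enoate | C=C[C@@](O)(C)CC[C@H](C(C)=C)[C@@](C)(CC(=O)OC(C)(C)C)/C=C/[N+](=O)[O-] | intermediate
15 | 2-methylpropanal | CC(C)C=O | starting material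
16 | tert-butyl (3R,4R,7R)-3-[(2R)-3,3-dimethyl-1-nitro-4-oxobutan-2-yl]-7-hydroxy-3,7-dimethyl-4-(prop-1-en-2-yl)non-8-enoate | C=C[C@@](O)(C)CC[C@H](C(C)=C)[C@@](C)(CC(=O)OC(C)(C)C)[C@H](C(C)(C)C=O)C[N+](=O)[O-] | intermediate
17 | (3R)-3-[(3R,4R,7R)-1-tert-butoxy-7-hydroxy-3,7-dimethyl-1-oxo-4-(prop-1-en-2-yl)non-8-en-3-yl]-2,2-dimethyl-4-nitrobutanoic acid | C=C[C@@](O)(C)CC[C@H](C(C)=C)[C@@](C)(CC(=O)OC(C)(C)C)[C@H](C(C)(C)C(=O)O)C[N+](=O)[O-] | intermediate (not isolated)
18 | tert-butyl (3R,4R,7R)-3-[(2R)-4-tert-butoxy-3,3-dimethyl-1-nitro-4-oxobutan-2-yl]-7-hydroxy-3,7-dimethyl-4-(prop-1-en-2-yl)non-8-enoate | C=C[C@@](O)(C)CC[C@H](C(C)=C)[C@@](C)(CC(=O)OC(C)(C)C)[C@H](C(C)(C)C(=O)OC(C)(C)C)C[N+](=O)[O-] | intermediate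
19 | tert-butyl 2-[(2R,4aS,5S,6R,8aR)-5-(2-tert-butoxy-2-oxoethyl)-2-ethenyl-2,5,8a-trimethyl-7-nitro-octahydro-2H-chromen-6-yl]-2-methylpropanoate (C7 epimers) | C=C[C@@]1(C)CC[C@H]2[C@@](C)(CC(=O)OC(C)(C)C)[C@H](C(C)(C)C(=O)OC(C)(C)C)C([N+](=O)[O-])C[C@@]2(C)O1 | intermediate
20 | tert-butyl 2-[(2R,4aS,5S,6R,8aR)-5-(2-tert-butoxy-2-oxoethyl)-2-ethenyl-2,5,8a-trimethyl-octahydro-2H-chromen-6-yl]-2-methylpropanoate | C=C[C@@]1(C)CC[C@H]2[C@@](C)(CC(=O)OC(C)(C)C)[C@H](C(C)(C)C(=O)OC(C)(C)C)CC[C@@]2(C)O1 | intermediate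
21 | 2-[(2R,4aS,5S,6R,8aR)-5-(carboxymethyl)-2-ethenyl-2,5,8a-trimethyl-octahydro-2H-chromen-6-yl]-2-methylpropanoic acid (CNP0186744.1) | C=C[C@@]1(C)CC[C@H]2[C@@](C)(CC(=O)O)[C@H](C(C)(C)C(=O)O)CC[C@@]2(C)O1 | target

**Step count and risks**

Total step count: 14. Longest linear sequence: 14 steps (from 1; the route is fully linear, with 4, 12 and 15 entering as building blocks).

Steps most likely to fail:

1. Step 12 (proposed new method). The α-nitroalkyl radical may close 5-exo instead of 6-endo, the nitronate may be over-oxidised to a carbonyl group, and the C8 cation may be intercepted by nitrate or lose a proton instead of being captured by the hydroxyl. The fallback uses known chemistry, sets out from 18 and comes back at 20. A Nef reaction of 18 (NaOMe, MeOH, then buffered aqueous TiCl3) gives tert-butyl (3R,4R,7R)-3-[(2R)-4-tert-butoxy-3,3-dimethyl-1,4-dioxobutan-2-yl]-7-hydroxy-3,7-dimethyl-4-(prop-1-en-2-yl)non-8-enoate F1. A Me2AlCl-promoted carbonyl-ene cyclisation of the aldehyde onto the isopropenyl group (CH2Cl2, −78 °C) forms the same C6–C7 bond and gives the methylidenecyclohexanol tert-butyl 2-[2-(2-tert-butoxy-2-oxoethyl)-6-hydroxy-3-(3-hydroxy-3-methylpent-4-en-1-yl)-2-methyl-4-methylidenecyclohexyl]-2-methylpropanoate F2. Hydrogen-atom-transfer hydroalkoxylation of the 1,1-disubstituted alkene (Co(salen), C16H14CoN2O2, with N-fluoro-2,4,6-trimethylpyridinium triflate and PhSiH3) closes the oxane under the same conformational lock and gives the 7-hydroxy analogue of 20, F3. Its O-[(methylsulfanyl)carbonothioyl] derivative F4 (NaH, CS2, MeI) is reduced with Bu3SnH and AIBN (Barton–McCombie deoxygenation) to 20.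

2. Step 10. The nitroalkene carries a quaternary carbon on its β-position and the enamine is tetrasubstituted, so the addition may be too slow or facial control may erode. The fallback sets out from 14 and comes back at 18: conjugate addition of the preformed lithium enolate of tert-butyl 2-methylpropanoate (LiN(i-Pr)2, THF, −78 °C, two equivalents because of the free hydroxyl) gives 18 directly, under substrate control (attack anti to the C9 branch on C10), and bypasses 16 and 17; no compound outside the list arises (F0).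

3. Step 4. The boron reagent may enolise the tert-butyl ester side instead of the allyl ester, or enantiofacial control over C9 may be incomplete. The fallback replaces the rearrangement by auxiliary-controlled conjugate addition, sets out from 2 and comes back at 7:
   - Ozonolysis of the trisubstituted alkene of 2 (O3, CH2Cl2–pyridine, −78 °C, then Me2S) gives (4R)-4-methyl-4-(triethylsilyloxy)hex-5-enal F5.
   - Wittig reaction with 4-benzyl-3-[(triphenylphosphoranylidene)acetyl]-1,3-oxazolidin-2-one (in the antipode that leads to the 3S adduct F7) gives 4-benzyl-3-[(2E,6R)-6-methyl-6-(triethylsilyloxy)octa-2,7-dienoyl]-1,3-oxazolidin-2-one F6.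
   - Addition of CH2=C(CH3)MgBr with CuBr·SMe2 to the chelated s-cis enoyl imide, anti to the benzyl group, gives 4-benzyl-3-[(3S,6R)-6-methyl-3-(prop-1-en-2-yl)-6-(triethylsilyloxy)oct-7-enoyl]-1,3-oxazolidin-2-one F7.
   - LiOH/H2O2 releases (3S,6R)-6-methyl-3-(prop-1-en-2-yl)-6-(triethylsilyloxy)oct-7-enoic acid F8.
   - Iodolactonisation (I2, NaHCO3) gives (4S)-5-(iodomethyl)-5-methyl-4-[(3R)-3-methyl-3-(triethylsilyloxy)pent-4-en-1-yl]oxolan-2-one F9.
   - Alkylation of its lithium enolate with tert-butyl bromoacetate (anti to the C9 side chain) gives 7, which is methylated as in step 6.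

**Further compounds**

F1 | step 12 | tert-butyl (3R,4R,7R)-3-[(2R)-4-tert-butoxy-3,3-dimethyl-1,4-dioxobutan-2-yl]-7-hydroxy-3,7-dimethyl-4-(prop-1-en-2-yl)non-8-enoate | C=C[C@@](O)(C)CC[C@H](C(C)=C)[C@@](C)(CC(=O)OC(C)(C)C)[C@H](C(C)(C)C(=O)OC(C)(C)C)C=O
F2 | step 12 | tert-butyl 2-[2-(2-tert-butoxy-2-oxoethyl)-6-hydroxy-3-(3-hydroxy-3-methylpent-4-en-1-yl)-2-methyl-4-methylidenecyclohexyl]-2-methylpropanoate (configurations as in 18, carbinol epimers) | C=C[C@@](O)(C)CC[C@H]1[C@@](C)(CC(=O)OC(C)(C)C)[C@H](C(C)(C)C(=O)OC(C)(C)C)C(O)CC1=C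
F3 | step 12 | tert-butyl 2-[(2R,4aS,5S,6R,8aR)-5-(2-tert-butoxy-2-oxoethyl)-2-ethenyl-7-hydroxy-2,5,8a-trimethyl-octahydro-2H-chromen-6-yl]-2-methylpropanoate (C7 epimers) | C=C[C@@]1(C)CC[C@H]2[C@@](C)(CC(=O)OC(C)(C)C)[C@H](C(C)(C)C(=O)OC(C)(C)C)C(O)C[C@@]2(C)O1
F4 | step 12 | tert-butyl 2-[(2R,4aS,5S,6R,8aR)-5-(2-tert-butoxy-2-oxoethyl)-2-ethenyl-2,5,8a-trimethyl-7-{[(methylsulfanyl)carbonothioyl]oxy}-octahydro-2H-chromen-6-yl]-2-methylpropanoate (C7 epimers) | C=C[C@@]1(C)CC[C@H]2[C@@](C)(CC(=O)OC(C)(C)C)[C@H](C(C)(C)C(=O)OC(C)(C)C)C(OC(=S)SC)C[C@@]2(C)O1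
F0 | step 10 | none | none
F5 | step 4 | (4R)-4-methyl-4-(triethylsilyloxy)hex-5-enal | C=C[C@@](O[Si](CC)(CC)CC)(C)CCC=O
F6 | step 4 | 4-benzyl-3-[(2E,6R)-6-methyl-6-(triethylsilyloxy)octa-2,7-dienoyl]-1,3-oxazolidin-2-one (one enantiomer of the auxiliary, its stereocenter left unspecified in the SMILES of F6 and F7) | C=C[C@@](O[Si](CC)(CC)CC)(C)CC/C=C/C(=O)N1C(Cc2ccccc2)COC1=O
F7 | step 4 | 4-benzyl-3-[(3S,6R)-6-methyl-3-(prop-1-en-2-yl)-6-(triethylsilyloxy)oct-7-enoyl]-1,3-oxazolidin-2-one | C=C[C@@](O[Si](CC)(CC)CC)(C)CC[C@H](C(C)=C)CC(=O)N1C(Cc2ccccc2)COC1=O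
F8 | step 4 | (3S,6R)-6-methyl-3-(prop-1-en-2-yl)-6-(triethylsilyloxy)oct-7-enoic acid | C=C[C@@](O[Si](CC)(CC)CC)(C)CC[C@H](C(C)=C)CC(=O)O
F9 | step 4 | (4S)-5-(iodomethyl)-5-methyl-4-[(3R)-3-methyl-3-(triethylsilyloxy)pent-4-en-1-yl]oxolan-2-one (C5 epimers) | C=C[C@@](O[Si](CC)(CC)CC)(C)CC[C@H]1CC(=O)OC1(C)CI
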